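**Retrosynthetic overview**

1. Last C–C bond: C4(upper unit)–C6(middle unit), by interflavan Friedel–Crafts alkylation of a middle unit blocked at C8 by Br with a doubly Br-capped 4-alkoxy-epicatechin cation; global hydrogenolysis ends the route.
2. The lower 6-linked epicatechin unit is not made by arylating a flavan. Its rings C and A are built in one flask from an open chain, so the C4(middle)–C6(lower) bond exists before ring A does and no 6-versus-8 choice arises.
3. Enabling feature: ring A of the lower unit is a phloroglucinol ring, the enol form of a cyclohexane-1,3,5-trione in which the oxygenated carbons C5, C7 and C8a alternate with C4a, C6 and C8. C8a is thus a masked β-diketone carbon and can be the β-carbon of an ynone (alkyne C8≡C8a) that the C2 hydroxyl oxygen (O1) attacks; C7 is the ynone carbonyl, C6 its α-carbon carrying the middle flavan, and C5 an ester carbon on C4a.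
4. Precursor: C4 alkylation of 8-bromo-4β-(2-ethoxyethoxy)-tetra-O-benzylepicatechin with the silyl enol ether of a methyl alkynyl ketone. The chain gets C2/C3 from an Evans syn-glycolate aldol and a geminal diester at C4a from malonate alkylation and alkynylation; the second ester is a traceless activator.
5. Ring order: rings of the middle unit (from epicatechin) → ring C of the lower unit (O1–C8a) → ring A of the lower unit (C5–C6), same flask → attachment of the upper unit.

Key step: step 14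

Remark: the target is read as epicatechin-(4β→6)-epicatechin-(4β→6)-epicatechin, all units (2R,3R), both interflavan bonds trans to the neighbouring 3-OH.

**Route**

Step 1
Reactants: 1 (−)-epicatechin
Product: 2 5,7,3′,4′-tetra-O-benzyl-(−)-epicatechin
Conditions: BnBr, K2CO3, DMF, 0 °C → rt
Reagents that add atoms: benzyl bromide, BrCc1ccccc1
Why: Williamson etherification of the four phenols, which are far more acidic than the secondary 3-OH, so the alcohol stays free and the 2R,3R centres are untouched.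

Step 2
Reactants: 2 5,7,3′,4′-tetra-O-benzyl-(−)-epicatechin
Product: 3 (2R,3R,4S)-5,7-bis(benzyloxy)-2-[3,4-bis(benzyloxy)phenyl]-4-(2-ethoxyethoxy)chroman-3-ol (4β ether)
Conditions: DDQ, 2-ethoxyethanol, CH2Cl2, rt
Reagents that add atoms: 2-ethoxyethanol, CCOCCO
Why: DDQ benzylic oxidation, in which hydride abstraction at C4 gives a cation stabilised by O1 and the 5,7-benzyloxy groups that the alcohol should trap anti to the axial 3-OH (3,4-trans, 4β).

Step 3
Reactants: 3 4β-(2-ethoxyethoxy) ether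
Product: 4 (2R,3R,4S)-5,7-bis(benzyloxy)-2-[3,4-bis(benzyloxy)phenyl]-8-bromo-4-(2-ethoxyethoxy)chroman-3-ol
Conditions: NBS (1.05 equiv), CH2Cl2, −78 → 0 °C, dark
Reagents that add atoms: N-bromosuccinimide, O=C1CCC(=O)N1Br
Why: electrophilic aromatic bromination, expected at C8 because C6 lies between two benzyloxy groups and is buttressed by the C4 substituent.

Step 4
Reactants: 3 4β-(2-ethoxyethoxy) ether
Product: 5 (2R,3R,4S)-5,7-bis(benzyloxy)-2-[3,4-bis(benzyloxy)phenyl]-6,8-dibromo-4-(2-ethoxyethoxy)chroman-3-ol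
Conditions: NBS (2.2 equiv), CH2Cl2, −20 °C → rt, dark
Reagents that add atoms: N-bromosuccinimide, O=C1CCC(=O)N1Br
Why: exhaustive electrophilic bromination of the only two free positions of the phloroglucinol-type ring A, which caps this unit against self-condensation when it later serves as the electrophile.

Step 5
Reactants: 6 (S)-4-benzyloxazolidin-2-one; 7 benzyloxyacetyl chloride
Product: 8 (S)-4-benzyl-3-[2-(benzyloxy)acetyl]oxazolidin-2-one
Conditions: n-BuLi, THF, −78 °C; then 7, −78 → 0 °C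
Reagents that add atoms: none
Why: N-acylation of the lithiated oxazolidinone by the acid chloride, the standard entry to Evans glycolate imides.

Step 6
Reactants: 8 glycolate imide; 9 3,4-bis(benzyloxy)benzaldehyde
Product: 10 (S)-4-benzyl-3-[(2S,3R)-2-(benzyloxy)-3-[3,4-bis(benzyloxy)phenyl]-3-hydroxypropanoyl]oxazolidin-2-one
Conditions: Bu2BOTf, Et3N, CH2Cl2, −78 → 0 °C; then 9, −78 → 0 °C; pH 7 buffer, MeOH, H2O2
Reagents that add atoms: none
Why: Evans syn-aldol reaction, in which the Z boron enolate reacts through a Zimmerman–Traxler chair on the face opposite the benzyl group of the auxiliary and so sets both the future C3 (benzyloxy) and C2 (carbinol) centres in the syn relationship and absolute sense of (2R,3R)-epicatechin.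

Step 7
Reactants: 10 syn-aldol adduct
Product: 11 (S)-4-benzyl-3-[(2S,3R)-2-(benzyloxy)-3-[3,4-bis(benzyloxy)phenyl]-3-[(tert-butyldimethylsilyl)oxy]propanoyl]oxazolidin-2-one
Conditions: TBSOTf, 2,6-lutidine, CH2Cl2, 0 °C
Reagents that add atoms: tert-butyldimethylsilyl triflate, CC(C)(C)[Si](C)(C)OS(=O)(=O)C(F)(F)F
Why: silylation of the secondary benzylic alcohol under non-nucleophilic base, which blocks retro-aldol cleavage and keeps the future O1 masked until ring C is to be closed.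

Step 8
Reactants: 11 silylated aldol adduct
Product: 12 (2R,3R)-2-(benzyloxy)-3-[3,4-bis(benzyloxy)phenyl]-3-[(tert-butyldimethylsilyl)oxy]propan-1-ol
Conditions: LiBH4, MeOH (1 equiv), THF, 0 °C
Reagents that add atoms: none
Why: reductive cleavage of the N-acyl oxazolidinone to the primary alcohol, which releases the auxiliary and leaves both stereocentres untouched.

Step 9
Reactants: 12 primary alcohol; 13 dimethyl malonate
Product: 15 dimethyl 2-[(2R,3R)-2-(benzyloxy)-3-[3,4-bis(benzyloxy)phenyl]-3-[(tert-butyldimethylsilyl)oxy]propyl]malonate, via primary triflate 14 (not isolated)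
Conditions: Tf2O, 2,6-lutidine, CH2Cl2, −78 °C; then 13, NaH, THF, 0 °C → rt
Reagents that add atoms: none
Why: malonic ester alkylation by SN2 displacement of a primary triflate, chosen because the β-alkoxy, β-branched carbon is too sluggish as a halide; no stereocentre is involved.

Step 10
Reactants: 16 but-3-yn-2-one
Product: 17 4-bromobut-3-yn-2-one
Conditions: NBS, AgNO3 (cat.), acetone, rt
Reagents that add atoms: N-bromosuccinimide, O=C1CCC(=O)N1Br
Why: silver-catalysed bromination of a terminal alkyne C–H with NBS.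

Step 11
Reactants: 15 alkylated malonate; 17 4-bromobut-3-yn-2-one
Product: 18 dimethyl 2-[(2R,3R)-2-(benzyloxy)-3-[3,4-bis(benzyloxy)phenyl]-3-[(tert-butyldimethylsilyl)oxy]propyl]-2-(3-oxobut-1-yn-1-yl)malonate
Conditions: NaH, THF, 0 °C; then 17, −78 → 0 °C
Reagents that add atoms: none
Why: nucleophilic acetylenic substitution, in which the tertiary malonate anion adds to the bromine-bearing β-carbon of the ynone and bromide is eliminated, creating the quaternary future C4a with the alkyne (future C8a≡C8) and both esters in place.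

Step 12
Reactants: 18 methyl alkynyl ketone; 4 8-bromo 4β-(2-ethoxyethoxy) ether
Product: 20 dimethyl 2-[(2R,3R)-2-(benzyloxy)-3-[3,4-bis(benzyloxy)phenyl]-3-[(tert-butyldimethylsilyl)oxy]propyl]-2-{4-[(2R,3R,4S)-5,7-bis(benzyloxy)-2-[3,4-bis(benzyloxy)phenyl]-8-bromo-3-hydroxychroman-4-yl]-3-oxobut-1-yn-1-yl}malonate, via TMS enol ether 19 (not isolated)
Conditions: 18, TMSOTf, Et3N, CH2Cl2, 0 °C; then 4 (1.2 equiv), TMSOTf, −78 → −40 °C; aq. NaHCO3, then 1 M HCl/THF, 0 °C
Reagents that add atoms: none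
Why: Mukaiyama-type SN1 alkylation, in which TMSOTf ionises the C4 ether of 4 and the only enol silane that 18 can form (C4a is quaternary) adds to the cation anti to the axial C3 oxygen, which should give the 3,4-trans (4β) C4–CH2 bond that becomes the C4–C6 interflavan bond.

Step 13
Reactants: 20 silyl-protected ynone
Product: 21 dimethyl 2-[(2R,3R)-2-(benzyloxy)-3-[3,4-bis(benzyloxy)phenyl]-3-hydroxypropyl]-2-{4-[(2R,3R,4S)-5,7-bis(benzyloxy)-2-[3,4-bis(benzyloxy)phenyl]-8-bromo-3-hydroxychroman-4-yl]-3-oxobut-1-yn-1-yl}malonate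
Conditions: HF·pyridine, pyridine, THF, 0 °C → rt
Reagents that add atoms: none
Why: buffered fluoride desilylation frees the benzylic hydroxyl (future O1) under conditions too weakly basic to start the cyclisation and too weakly acidic to ionise the electron-rich benzylic carbinol.

Step 14
Reactants: 21 δ-hydroxy ynone geminal diester
Product: 24 5,7,3′,4′-tetra-O-benzyl-8-bromo-(−)-epicatechin-(4β→6)-3-O,3′,4′-tri-O-benzyl-(−)-epicatechin (lower unit with free 5-OH and 7-OH), via oxa-Michael enol ether 22 (not isolated), via Dieckmann keto ester 23 (not isolated)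
Conditions: NaOMe (5 equiv), MeOH/THF 1:1 (degassed, under argon), 0 °C, then 60 °C; AcOH
Reagents that add atoms: none
Why: Proposed new method: methoxide generates the alkoxide of the C2 hydroxyl, which adds 6-exo-dig to the ynone β-carbon (C8a) and closes ring C through the O1–C8a bond as the cyclic vinylogous ester 22; its only enolisable position, the CH2 that carries the upper flavan (C6), then attacks one of the two non-enolisable geminal esters on C4a in a 6-(enolendo)-exo-trig Dieckmann closure of ring A (23), and methoxide removes the second ester by retro-Claisen cleavage, the leaving carbanion being the aromatic phloroglucinol dianion of 24. The closest known reaction types are the base-mediated 6-exo-dig oxa-Michael cyclisation of δ-hydroxy ynones, the Michael–Dieckmann synthesis of cyclohexane-1,3-diones and resorcinols from enones or ynones and malonates, the biomimetic Claisen aromatisation of 3,5-dioxo esters to phloroglucinols, and the dealkoxycarbonylative aromatisation of 2,2-disubstituted β-keto esters. No new stereocentre survives: C2 and C3 of ring C come unchanged from the aldol-derived chain because the O1–C8a bond forms at a remote sp carbon, and the transient centres at C4a and C6 are erased on aromatisation. The step needs attack of O1 (not another oxygen) at C8a and closure of ring A on C6 rather than C8; the first is secured by the benzyl ether on the C3 oxygen (no 5-exo competitor) and by the polarity of the ynone, the second by connectivity, since the interflavan carbon is the ketone α-carbon and C4a is quaternary, so only one enolate and one six-membered closure exist. The E and Z isomers of 22, any open-chain methoxide adduct of the ynone and any lactone from O1 and a malonate ester should all equilibrate by addition–elimination or transesterification under methoxide, and premature loss of one ester still leaves a ketone-enolate Dieckmann pathway, so every branch should drain through the one irreversible event, aromatisation.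

Step 15
Reactants: 24 dimer with free 5-OH and 7-OH on the lower unit
Product: 25 bis(benzyl carbonate) of 24 at the lower 5-O and 7-O
Conditions: CbzCl (2.3 equiv), K2CO3, acetone, 0 °C → rt
Reagents that add atoms: benzyl chloroformate, O=C(Cl)OCc1ccccc1
Why: phenol-selective carbonate formation, which turns the two donor groups of the lower ring A into weakly donating acyloxy groups so that its free C8 no longer competes in the next Friedel–Crafts step, and which is removable by hydrogenolysis.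

Step 16
Reactants: 25 carbonate-deactivated dimer; 5 6,8-dibromo 4β-(2-ethoxyethoxy) ether
Product: 26 fully protected trimer: 6,8-dibromo-tetra-O-benzylepicatechin-(4β→6)-8-bromo-tetra-O-benzylepicatechin-(4β→6)-3-O,3′,4′-tri-O-benzyl-5,7-bis-O-(benzyloxycarbonyl)epicatechin
Conditions: TMSOTf (0.5 equiv), CH2Cl2, −78 → −30 °C; Et3N quench
Reagents that add atoms: none
Why: Lewis-acid interflavan Friedel–Crafts alkylation in the halogen-capping manner, where the cation from 5 cannot self-condense, the only activated free arene position of 25 is C6 of its upper unit (C8 carries Br), and attack anti to the 3-OH should set the second 4β bond.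

Step 17
Reactants: 26 fully protected trimer
Product: 27 epicatechin-(4β→6)-epicatechin-(4β→6)-epicatechin (target)
Conditions: H2 (1 atm), Pd(OH)2/C, Et3N, THF/MeOH/H2O, rt
Reagents that add atoms: none
Why: catalytic hydrogenolysis cleaves the eleven benzyl ethers and the two benzyl carbonates (with loss of CO2) and reduces the three aryl C–Br bonds, while Et3N traps HBr so the acid-labile interflavan bonds and all stereocentres should survive.

**Compound list**

1 | (−)-epicatechin, (2R,3R)-2-(3,4-dihydroxyphenyl)chroman-3,5,7-triol | Oc1cc(O)c2c(c1)O[C@H](c1ccc(O)c(O)c1)[C@H](O)C2 | starting material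
2 | 5,7,3′,4′-tetra-O-benzyl-(−)-epicatechin | C(c1ccccc1)Oc1cc(OCc3ccccc3)c2c(c1)O[C@H](c1ccc(OCc3ccccc3)c(OCc3ccccc3)c1)[C@H](O)C2 | intermediate
3 | (2R,3R,4S)-5,7-bis(benzyloxy)-2-[3,4-bis(benzyloxy)phenyl]-4-(2-ethoxyethoxy)chroman-3-ol | C(c1ccccc1)Oc1cc(OCc3ccccc3)c2c(c1)O[C@H](c1ccc(OCc3ccccc3)c(OCc3ccccc3)c1)[C@H](O)[C@H]2OCCOCC | intermediate
4 | 8-bromo derivative of 3 | C(c1ccccc1)Oc1cc(OCc3ccccc3)c2c(c1Br)O[C@H](c1ccc(OCc3ccccc3)c(OCc3ccccc3)c1)[C@H](O)[C@H]2OCCOCC | intermediate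
5 | 6,8-dibromo derivative of 3 | C(c1ccccc1)Oc1c(Br)c(OCc3ccccc3)c2c(c1Br)O[C@H](c1ccc(OCc3ccccc3)c(OCc3ccccc3)c1)[C@H](O)[C@H]2OCCOCC | intermediate
6 | (S)-4-benzyloxazolidin-2-one | O=C1N[C@@H](Cc2ccccc2)CO1 | starting material
7 | benzyloxyacetyl chloride | O=C(Cl)COCc1ccccc1 | starting material
8 | (S)-4-benzyl-3-[2-(benzyloxy)acetyl]oxazolidin-2-one | O=C(COCc1ccccc1)N1[C@@H](Cc2ccccc2)COC1=O | intermediate
9 | 3,4-bis(benzyloxy)benzaldehyde | O=Cc1ccc(OCc2ccccc2)c(OCc2ccccc2)c1 | starting material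
10 | (S)-4-benzyl-3-[(2S,3R)-2-(benzyloxy)-3-[3,4-bis(benzyloxy)phenyl]-3-hydroxypropanoyl]oxazolidin-2-one | O=C([C@@H](OCc1ccccc1)[C@@H](c1ccc(OCc2ccccc2)c(OCc2ccccc2)c1)O)N1[C@@H](Cc2ccccc2)COC1=O | intermediate
11 | tert-butyldimethylsilyl ether of 10 | O=C([C@@H](OCc1ccccc1)[C@@H](c1ccc(OCc2ccccc2)c(OCc2ccccc2)c1)O[Si](C)(C)C(C)(C)C)N1[C@@H](Cc2ccccc2)COC1=O | intermediate
12 | (2R,3R)-2-(benzyloxy)-3-[3,4-bis(benzyloxy)phenyl]-3-[(tert-butyldimethylsilyl)oxy]propan-1-ol | OC[C@@H](OCc1ccccc1)[C@@H](c1ccc(OCc2ccccc2)c(OCc2ccccc2)c1)O[Si](C)(C)C(C)(C)C | intermediate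
13 | dimethyl malonate | COC(=O)CC(=O)OC | starting material
14 | (2R,3R)-2-(benzyloxy)-3-[3,4-bis(benzyloxy)phenyl]-3-[(tert-butyldimethylsilyl)oxy]propyl triflate | FC(F)(F)S(=O)(=O)OC[C@@H](OCc1ccccc1)[C@@H](c1ccc(OCc2ccccc2)c(OCc2ccccc2)c1)O[Si](C)(C)C(C)(C)C | intermediate
15 | dimethyl 2-[(2R,3R)-2-(benzyloxy)-3-[3,4-bis(benzyloxy)phenyl]-3-[(tert-butyldimethylsilyl)oxy]propyl]malonate | COC(=O)C(C(=O)OC)C[C@@H](OCc1ccccc1)[C@@H](c1ccc(OCc2ccccc2)c(OCc2ccccc2)c1)O[Si](C)(C)C(C)(C)C | intermediate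
16 | but-3-yn-2-one | CC(=O)C#C | starting material
17 | 4-bromobut-3-yn-2-one | CC(=O)C#CBr | intermediate
18 | dimethyl 2-[(2R,3R)-2-(benzyloxy)-3-[3,4-bis(benzyloxy)phenyl]-3-[(tert-butyldimethylsilyl)oxy]propyl]-2-(3-oxobut-1-yn-1-yl)malonate | CC(=O)C#CC(C(=O)OC)(C(=O)OC)C[C@@H](OCc1ccccc1)[C@@H](c1ccc(OCc2ccccc2)c(OCc2ccccc2)c1)O[Si](C)(C)C(C)(C)C | intermediate
19 | trimethylsilyl enol ether of 18, dimethyl 2-[(2R,3R)-…propyl]-2-[3-(trimethylsilyloxy)but-3-en-1-yn-1-yl]malonate | C=C(O[Si](C)(C)C)C#CC(C(=O)OC)(C(=O)OC)C[C@@H](OCc1ccccc1)[C@@H](c1ccc(OCc2ccccc2)c(OCc2ccccc2)c1)O[Si](C)(C)C(C)(C)C | intermediate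
20 | dimethyl 2-[(2R,3R)-2-(benzyloxy)-3-[3,4-bis(benzyloxy)phenyl]-3-[(tert-butyldimethylsilyl)oxy]propyl]-2-{4-[(2R,3R,4S)-5,7-bis(benzyloxy)-2-[3,4-bis(benzyloxy)phenyl]-8-bromo-3-hydroxychroman-4-yl]-3-oxobut-1-yn-1-yl}malonate | C(c1ccccc1)Oc1cc(OCc3ccccc3)c2c(c1Br)O[C@H](c1ccc(OCc3ccccc3)c(OCc3ccccc3)c1)[C@H](O)[C@H]2CC(=O)C#CC(C(=O)OC)(C(=O)OC)C[C@@H](OCc1ccccc1)[C@@H](c1ccc(OCc3ccccc3)c(OCc3ccccc3)c1)O[Si](C)(C)C(C)(C)C | intermediate
21 | desilylated 20 (free benzylic 3-hydroxypropyl alcohol, 2R,3R) | C(c1ccccc1)Oc1cc(OCc3ccccc3)c2c(c1Br)O[C@H](c1ccc(OCc3ccccc3)c(OCc3ccccc3)c1)[C@H](O)[C@H]2CC(=O)C#CC(C(=O)OC)(C(=O)OC)C[C@@H](OCc1ccccc1)[C@@H](c1ccc(OCc3ccccc3)c(OCc3ccccc3)c1)O | intermediate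
22 | dimethyl (2R,3R)-3-(benzyloxy)-2-[3,4-bis(benzyloxy)phenyl]-6-{(E)-3-[(2R,3R,4S)-5,7-bis(benzyloxy)-2-[3,4-bis(benzyloxy)phenyl]-8-bromo-3-hydroxychroman-4-yl]-2-oxopropylidene}tetrahydropyran-5,5-dicarboxylate | C(c1ccccc1)Oc1cc(OCc3ccccc3)c2c(c1Br)O[C@H](c1ccc(OCc3ccccc3)c(OCc3ccccc3)c1)[C@H](O)[C@H]2CC(=O)/C=C1\C(C(=O)OC)(C(=O)OC)C[C@@H](OCc3ccccc3)[C@@H](c3ccc(OCc4ccccc4)c(OCc4ccccc4)c3)O1 | intermediate
23 | methyl (2R,3R)-3-(benzyloxy)-2-[3,4-bis(benzyloxy)phenyl]-6-[(2R,3R,4S)-5,7-bis(benzyloxy)-2-[3,4-bis(benzyloxy)phenyl]-8-bromo-3-hydroxychroman-4-yl]-5,7-dioxo-2,3,4,5,6,7-hexahydro-4aH-chromene-4a-carboxylate (C4a and C6 undefined, present as its enolate) | C(c1ccccc1)Oc1cc(OCc3ccccc3)c2c(c1Br)O[C@H](c1ccc(OCc3ccccc3)c(OCc3ccccc3)c1)[C@H](O)[C@H]2C1C(=O)C=C3O[C@H](c4ccc(OCc5ccccc5)c(OCc5ccccc5)c4)[C@H](OCc4ccccc4)CC3(C(=O)OC)C1=O | intermediate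
24 | 5,7,3′,4′-tetra-O-benzyl-8-bromoepicatechin-(4β→6)-3-O,3′,4′-tri-O-benzylepicatechin | C(c1ccccc1)Oc1cc(OCc3ccccc3)c2c(c1Br)O[C@H](c1ccc(OCc3ccccc3)c(OCc3ccccc3)c1)[C@H](O)[C@H]2c1c(O)cc3c(c1O)C[C@@H](OCc1ccccc1)[C@@H](c1ccc(OCc4ccccc4)c(OCc4ccccc4)c1)O3 | intermediate
25 | 5,7,3′,4′-tetra-O-benzyl-8-bromoepicatechin-(4β→6)-3-O,3′,4′-tri-O-benzyl-5,7-bis-O-(benzyloxycarbonyl)epicatechin | C(c1ccccc1)Oc1cc(OCc3ccccc3)c2c(c1Br)O[C@H](c1ccc(OCc3ccccc3)c(OCc3ccccc3)c1)[C@H](O)[C@H]2c1c(OC(=O)OCc3ccccc3)cc3c(c1OC(=O)OCc1ccccc1)C[C@@H](OCc1ccccc1)[C@@H](c1ccc(OCc4ccccc4)c(OCc4ccccc4)c1)O3 | intermediate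
26 | 5,7,3′,4′-tetra-O-benzyl-6,8-dibromoepicatechin-(4β→6)-5,7,3′,4′-tetra-O-benzyl-8-bromoepicatechin-(4β→6)-3-O,3′,4′-tri-O-benzyl-5,7-bis-O-(benzyloxycarbonyl)epicatechin | C(c1ccccc1)Oc1c(Br)c(OCc3ccccc3)c2c(c1Br)O[C@H](c1ccc(OCc3ccccc3)c(OCc3ccccc3)c1)[C@H](O)[C@H]2c1c(OCc3ccccc3)c(Br)c2c(c1OCc1ccccc1)[C@H](c1c(OC(=O)OCc3ccccc3)cc3c(c1OC(=O)OCc1ccccc1)C[C@@H](OCc1ccccc1)[C@@H](c1ccc(OCc4ccccc4)c(OCc4ccccc4)c1)O3)[C@@H](O)[C@@H](c1ccc(OCc3ccccc3)c(OCc3ccccc3)c1)O2 | intermediate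
27 | epicatechin-(4β→6)-epicatechin-(4β→6)-epicatechin (CNP0163146.2) | Oc1cc(O)c2c(c1)O[C@H](c1ccc(O)c(O)c1)[C@H](O)[C@H]2c1c(O)cc2c(c1O)[C@H](c1c(O)cc3c(c1O)C[C@@H](O)[C@@H](c1ccc(O)c(O)c1)O3)[C@@H](O)[C@@H](c1ccc(O)c(O)c1)O2 | target

**Step count and risks**

Total step count: 17. Longest linear sequence: 12 steps (5, 6, 7, 8, 9, 11, 12, 13, 14, 15, 16, 17).

Steps most likely to fail:

Step 14 (key step). The cascade may leak in two ways: methoxide may capture the ynone and ring A may then close before O1 has exchanged in, or base may cleave the acyl–alkyne bond before the oxa-Michael addition. The fallback gives up the ring construction and uses known halogen-capping interflavan chemistry. It sets out from 2, which is monobrominated with NBS (CH2Cl2, −78 °C) to 8-bromo-5,7,3′,4′-tetra-O-benzylepicatechin F1. Electrophile 4 is then coupled with an excess of this C8-blocked nucleophile (TMSOTf, CH2Cl2, −78 °C), which can only react at C6, to give 5,7,3′,4′-tetra-O-benzyl-8-bromoepicatechin-(4β→6)-5,7,3′,4′-tetra-O-benzyl-8-bromoepicatechin F2. A second coupling of the same kind with the capped electrophile 5 at the only free activated position gives the perbenzylated tetrabromo trimer F3. Hydrogenolysis with debromination (H2, Pd(OH)2/C, Et3N) brings the fallback back to the route at 27.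

Step 16. Arylation at C6 of the 4-substituted upper unit of 25 may be sluggish, since that carbon sits between two benzyloxy groups and is buttressed by the C4 substituent; the dibrominated donor 5 may also ionise reluctantly, and the lower ring may still compete. The fallback reverses the order of assembly: the 4→6 bond is made first on a monomer and the lower unit is built last by the same cascade. It sets out from 4, which is converted with 2,6-dimethylbenzenethiol and BF3·OEt2 (CH2Cl2, −78 °C) into 8-bromo-4β-(2,6-dimethylphenylthio)-5,7,3′,4′-tetra-O-benzylepicatechin F4, whose thioether is inert to TMSOTf at low temperature. Coupling with 5 (TMSOTf, −78 °C) at C6 gives the thioether dimer F5. Thiophilic activation with AgOSO2CF3 in the presence of enol silane 19 (from 18 as in step 12) gives the trimer-level silyl-protected ynone F6. HF·pyridine gives the δ-hydroxy ynone F7, and NaOMe in MeOH/THF as in step 14 gives 5,7,3′,4′-tetra-O-benzyl-6,8-dibromoepicatechin-(4β→6)-5,7,3′,4′-tetra-O-benzyl-8-bromoepicatechin-(4β→6)-3-O,3′,4′-tri-O-benzylepicatechin F8. Hydrogenolysis as in step 17 returns to the route at 27.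

Step 11. Halogen-philic attack of the hindered tertiary malonate anion on bromine, or a second conjugate addition to the product ynone, may erode the alkynylation. The fallback uses electrophilic alkynylation with a trivalent iodine reagent, then acylation. It sets out from 15, whose sodium enolate is treated with 1-[(trimethylsilyl)ethynyl]-1,2-benziodoxol-3(1H)-one and Bu4NF at −78 °C to give dimethyl 2-[(2R,3R)-2-(benzyloxy)-3-[3,4-bis(benzyloxy)phenyl]-3-[(tert-butyldimethylsilyl)oxy]propyl]-2-ethynylmalonate F9. Deprotonation of the alkyne with LiN(SiMe3)2 (THF, −78 °C) and acylation with N-methoxy-N-methylacetamide returns to the route at 18.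

Further compounds

F1 | step 14 | 8-bromo-5,7,3′,4′-tetra-O-benzyl-(−)-epicatechin | C(c1ccccc1)Oc1cc(OCc3ccccc3)c2c(c1Br)O[C@H](c1ccc(OCc3ccccc3)c(OCc3ccccc3)c1)[C@H](O)C2
F2 | step 14 | 5,7,3′,4′-tetra-O-benzyl-8-bromoepicatechin-(4β→6)-5,7,3′,4′-tetra-O-benzyl-8-bromoepicatechin | C(c1ccccc1)Oc1cc(OCc3ccccc3)c2c(c1Br)O[C@H](c1ccc(OCc3ccccc3)c(OCc3ccccc3)c1)[C@H](O)[C@H]2c1c(OCc3ccccc3)c(Br)c3c(c1OCc1ccccc1)C[C@@H](O)[C@@H](c1ccc(OCc4ccccc4)c(OCc4ccccc4)c1)O3
F3 | step 14 | 5,7,3′,4′-tetra-O-benzyl-6,8-dibromoepicatechin-(4β→6)-5,7,3′,4′-tetra-O-benzyl-8-bromoepicatechin-(4β→6)-5,7,3′,4′-tetra-O-benzyl-8-bromoepicatechin | C(c1ccccc1)Oc1c(Br)c(OCc3ccccc3)c2c(c1Br)O[C@H](c1ccc(OCc3ccccc3)c(OCc3ccccc3)c1)[C@H](O)[C@H]2c1c(OCc3ccccc3)c(Br)c2c(c1OCc1ccccc1)[C@H](c1c(OCc3ccccc3)c(Br)c3c(c1OCc1ccccc1)C[C@@H](O)[C@@H](c1ccc(OCc4ccccc4)c(OCc4ccccc4)c1)O3)[C@@H](O)[C@@H](c1ccc(OCc3ccccc3)c(OCc3ccccc3)c1)O2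
F4 | step 16 | 8-bromo-4β-(2,6-dimethylphenylthio)-5,7,3′,4′-tetra-O-benzylepicatechin | C(c1ccccc1)Oc1cc(OCc3ccccc3)c2c(c1Br)O[C@H](c1ccc(OCc3ccccc3)c(OCc3ccccc3)c1)[C@H](O)[C@H]2Sc1c(C)cccc1C
F5 | step 16 | 5,7,3′,4′-tetra-O-benzyl-6,8-dibromoepicatechin-(4β→6)-8-bromo-4β-(2,6-dimethylphenylthio)-5,7,3′,4′-tetra-O-benzylepicatechin | C(c1ccccc1)Oc1c(Br)c(OCc3ccccc3)c2c(c1Br)O[C@H](c1ccc(OCc3ccccc3)c(OCc3ccccc3)c1)[C@H](O)[C@H]2c1c(OCc3ccccc3)c(Br)c2c(c1OCc1ccccc1)[C@H](Sc1c(C)cccc1C)[C@@H](O)[C@@H](c1ccc(OCc3ccccc3)c(OCc3ccccc3)c1)O2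
F6 | step 16 | trimer-level silyl-protected ynone: the upper dimer of F5 carrying at C4β of its lower unit the CH2C(=O)C≡C–C(CO2Me)2–CH2–CH(OBn)–CH(OTBS)Ar chain of 20 | C(c1ccccc1)Oc1c(Br)c(OCc3ccccc3)c2c(c1Br)O[C@H](c1ccc(OCc3ccccc3)c(OCc3ccccc3)c1)[C@H](O)[C@H]2c1c(OCc3ccccc3)c(Br)c2c(c1OCc1ccccc1)[C@H](CC(=O)C#CC(C(=O)OC)(C(=O)OC)C[C@@H](OCc1ccccc1)[C@@H](c1ccc(OCc4ccccc4)c(OCc4ccccc4)c1)O[Si](C)(C)C(C)(C)C)[C@@H](O)[C@@H](c1ccc(OCc3ccccc3)c(OCc3ccccc3)c1)O2
F7 | step 16 | desilylated F6 (free benzylic alcohol) | C(c1ccccc1)Oc1c(Br)c(OCc3ccccc3)c2c(c1Br)O[C@H](c1ccc(OCc3ccccc3)c(OCc3ccccc3)c1)[C@H](O)[C@H]2c1c(OCc3ccccc3)c(Br)c2c(c1OCc1ccccc1)[C@H](CC(=O)C#CC(C(=O)OC)(C(=O)OC)C[C@@H](OCc1ccccc1)[C@@H](c1ccc(OCc4ccccc4)c(OCc4ccccc4)c1)O)[C@@H](O)[C@@H](c1ccc(OCc3ccccc3)c(OCc3ccccc3)c1)O2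
F8 | step 16 | 5,7,3′,4′-tetra-O-benzyl-6,8-dibromoepicatechin-(4β→6)-5,7,3′,4′-tetra-O-benzyl-8-bromoepicatechin-(4β→6)-3-O,3′,4′-tri-O-benzylepicatechin | C(c1ccccc1)Oc1c(Br)c(OCc3ccccc3)c2c(c1Br)O[C@H](c1ccc(OCc3ccccc3)c(OCc3ccccc3)c1)[C@H](O)[C@H]2c1c(OCc3ccccc3)c(Br)c2c(c1OCc1ccccc1)[C@H](c1c(O)cc3c(c1O)C[C@@H](OCc1ccccc1)[C@@H](c1ccc(OCc4ccccc4)c(OCc4ccccc4)c1)O3)[C@@H](O)[C@@H](c1ccc(OCc3ccccc3)c(OCc3ccccc3)c1)O2
F9 | step 11 | dimethyl 2-[(2R,3R)-2-(benzyloxy)-3-[3,4-bis(benzyloxy)phenyl]-3-[(tert-butyldimethylsilyl)oxy]propyl]-2-ethynylmalonate | C#CC(C(=O)OC)(C(=O)OC)C[C@@H](OCc1ccccc1)[C@@H](c1ccc(OCc2ccccc2)c(OCc2ccccc2)c1)O[Si](C)(C)C(C)(C)C
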